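I start with an easy division: target at the end over starting material charged, the end yield Y.

| flask | starting material | reagent | remark | time |
|---|---|---|---|---|
| south-east | 3.400 × 10⁻⁵ M | 0.35 mM | run made earlier |  |
| south-west | 4.1 × 10⁻⁴ M | 0.35 mM | run made earlier |  |
| Thursday's | 6.0 × 10⁻⁵ M | 0.350 mM |  | 4.0 min |
| Wednesday's | 1.2 × 10⁻⁴ M | 0.350 mM |  | 4.0 min |
| Saturday's | 2.5 × 10⁻⁴ M | 0.350 mM |  | 4.0 min |
| Monday's | 5.0 × 10⁻⁴ M | 0.350 mM |  | 4.0 min |

| run | time / min | target / % | starting material / % |
|---|---|---|---|
| south-east | 0.333 | 0.1 | 35.0 |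
| south-east | 0.667 | 0 | 15.9 |
| south-east | 1.50 | 0.5 | 7.3 |
| south-east | 4.00 | 4.2 | 5.2 |
| south-west | 1.00 | 0.7 | 22.0 |
| south-west | 2.00 | 0.6 | 15.5 |
| south-west | 3.00 | 1.0 | 12.7 |
| south-west | 4.00 | 1.5 | 11.4 |

(standard deviation of a reading: 0.3 percentage points)

- the earlier runs were read with a standard deviation of 0.3 percentage points
- "hardly changes" means that all values lie within two and a half points (for a concentration: within two and a half percent of the largest)

1. [target] at the end for Thursday's, Wednesday's, Saturday's, Monday's, in this order
2. the course of these numbers from the first flask to the last (hardly changes / rises, then falls / rises all the way / falls, then rises / falls all the way)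

In the first instants of the south-east run, starting material drops to 15.9% by 0.667 min while target reads 0%, so what leaves goes into forms I do not read. In the middle, at 1.50 min, starting material reads 7.3% and target 0.5%: this is the lag, the induction period. At the end, 4.00 min, target reads 4.2%, and 90.6% of the charge still stands unread. The south-west run, charged above the reagent's 0.35 mM, ends lower in percent of its charge, at 1.5%.

Target is a small correction to the charge, so I reckon the correction and nothing else. My own assumption is a straight line through these two end yields, each a reading with its scatter. Its slope S, here 71.8 L mol⁻¹, is the end yield lost per unit of charge, and H is the line's value at zero charge: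

S = (Y south-east − Y south-west) / (difference of charges) = 71.8 L mol⁻¹

H = Y south-east + S · c(starting material, south-east) = 4.44%

c(target) = c(starting material) · (H − S · c(starting material))

This product peaks at H/(2S) = 3.09 × 10⁻⁴ M, between Saturday's and Monday's charges. For the four flasks I commit to 2.41 × 10⁻⁶ M, 4.30 × 10⁻⁶ M, 6.62 × 10⁻⁶ M and 4.27 × 10⁻⁶ M.

The forecast gives 2.400 × 10⁻⁶ M, 4.300 × 10⁻⁶ M, 7.000 × 10⁻⁶ M and 3.500 × 10⁻⁶ M, with the course "rises, then falls". It stands above my line on Saturday's and below it on Monday's. Its words: “I expect a maximum near Saturday's flask, though Monday's value is uncertain.”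

The flasks give 1.99 × 10⁻⁶ M, 3.39 × 10⁻⁶ M, 4.78 × 10⁻⁶ M and 4.29 × 10⁻⁶ M, and the course is "rises, then falls".

    starting material ⇌ intermediate A (K = 8.60, k = 0.00870 s⁻¹)
    starting material + reagent ⇌ intermediate B (K = 27000 L mol⁻¹, k = 140 L mol⁻¹ s⁻¹)
    reagent + intermediate B ⇌ intermediate C (K = 88000 L mol⁻¹, k = 7.10 L mol⁻¹ s⁻¹)
    intermediate C → target (k = 0.00110 s⁻¹)
    reagent + target → over-reaction product (k = 1.80 L mol⁻¹ s⁻¹)

On Monday's flask, the slope S puts the end yield at 0.854%, and the flask has 0.857%. Monday's run without the falling level of reagent reaches 1.92 × 10⁻⁵ M, a yield of 3.83%, so that fall is a part of what S measures. On Thursday's flask, the line says 4.01% and the flask has 3.31%. Thursday's run without the falling level of reagent reaches 2.30 × 10⁻⁶ M, again a yield of 3.83%, so the same fall is a smaller part there. Of the changes tried on Thursday's flask, the length of the run has the largest single effect: a run ten times as long gives 2.25 × 10⁻⁵ M.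

The numbers in the tables are calculated on assumed constants.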